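The furan ring is read as a dehydrated 1,4-diketone, and that diketone is cut at the bond that joins furan C3 (methyl-bearing) to C4 (H-bearing). These atoms are the α-carbons of the carbonyls that become C2 (acid chain) and C5 (pentyl); both are donor sites, so the bond must be made oxidatively. Anodic oxidation of a regiodefined triethylsilyl enol ether of a C16 keto ester, its double bond pointing to the methyl-bearing carbon, in the presence of hept-1-en-2-yl acetate should forge the C3–C4 bond and deliver the open-chain diketone in one operation with the substitution pattern already fixed. Paal–Knorr closure and ester hydrolysis then finish the acid.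

Key step: step 6

Remark: locants C14–C17 used below belong to the docosanoate chain of the 1,4-diketone (C14 and C17 carbonyl carbons, C15 methyl-bearing, C16 methylene); they become furan C2, C5, C3 and C4. The target has no stereocentre.

Step 1
Reactants: 1 tetradecanedioic acid
Product: 2 14-methoxy-14-oxotetradecanoic acid
Conditions: MeOH (1.2 equiv), cat. H2SO4, THF, 60 °C, to about half esterification; 1 and diester recycled
Reagents that add atoms: methanol, CO
Why: Fischer esterification with limiting methanol: the two carboxyl groups are equivalent and far apart, so a statistical mixture is expected in which the half ester predominates near half conversion; insoluble 1 is filtered from cold CH2Cl2 and the neutral diester is removed by chromatography, both being recycled.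

Step 2
Reactants: 2 14-methoxy-14-oxotetradecanoic acid
Product: 4 methyl 14-[methoxy(methyl)amino]-14-oxotetradecanoate, via acyl imidazolide 3 (not isolated)
Conditions: CDI (1.1 equiv), CH2Cl2, rt; then MeNH(OMe)·HCl (1.2 equiv), rt
Reagents that add atoms: N,O-dimethylhydroxylamine hydrochloride, CNOC.Cl; 1,1'-carbonyldiimidazole, O=C(n1ccnc1)n1ccnc1 (supplies the imidazolyl group of 3 only)
Why: Weinreb amide synthesis through an acyl imidazole: CDI activates only the free carboxyl group, and the amine, liberated from its hydrochloride by the imidazole set free, displaces imidazole while the methyl ester stays untouched.

Step 3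
Reactants: 4 methyl 14-[methoxy(methyl)amino]-14-oxotetradecanoate; 5 vinylmagnesium bromide
Product: 7 methyl 14-oxohexadec-15-enoate, via magnesium chelate 6 (not isolated)
Conditions: CH2=CHMgBr (1.3 equiv), THF, −20 °C; inverse quench into cold 1 M HCl
Reagents that add atoms: none
Why: Weinreb ketone synthesis: the Grignard reagent adds once to the N-methoxy-N-methylamide, which is activated by chelation and reacts ahead of the remote methyl ester at low temperature, to give a stable five-membered magnesium chelate that releases the vinyl ketone only on quenching, and the cold acidic inverse quench protonates the liberated N,O-dimethylhydroxylamine before it can add to the enone.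

Step 4
Reactants: 7 methyl 14-oxohexadec-15-enoate; 8 triethylsilane
Product: 9 methyl (Z)-14-(triethylsilyloxy)hexadec-14-enoate
Conditions: Et3SiH (1.2 equiv), RhCl(PPh3)3 (1 mol%), toluene, 50 °C; filtration through Et3N-deactivated silica
Reagents that add atoms: none
Why: 1,4-Hydrosilylation of an enone with a monohydrosilane under catalysis by monovalent rhodium: Si–H adds to the metal, hydride is passed to the terminal vinyl carbon of the s-cis enone (which becomes the methyl group) and silicon ends on oxygen, so the enol double bond can lie only between C14 and C15 and the Z geometry follows from the s-cis arrangement; either geometry would serve the next step and the ester is not reduced.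

Step 5
Reactants: 10 hept-1-yne
Product: 11 hept-1-en-2-yl acetate
Conditions: AcOH (1.1 equiv), [RuCl2(p-cymene)]2 (0.5 mol%), P(2-furyl)3 (1 mol%), Na2CO3 (2 mol%), toluene, 50 °C; distillation
Reagents that add atoms: acetic acid, CC(=O)O
Why: Ruthenium-catalysed Markovnikov hydro-acyloxylation of a terminal alkyne: acetate attacks the internal carbon of the alkyne held on divalent ruthenium and protonolysis of the Ru–C bond releases the 1-alken-2-yl ester, so the double bond is terminal and the addition is free of by-products.

Step 6
Reactants: 9 methyl (Z)-14-(triethylsilyloxy)hexadec-14-enoate; 11 hept-1-en-2-yl acetate
Product: 12 racemic methyl 15-methyl-14,17-dioxodocosanoate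
Conditions: graphite anode, Pt cathode, undivided cell, constant current (ca. 1 mA cm−2, 2.2 F mol−1), LiClO4 (0.1 M), 2,6-lutidine (3 equiv), 11 (8 equiv), MeCN–MeOH 4:1, 0 °C; 9 added slowly during the electrolysis
Reagents that add atoms: none
Why: Proposed new method: the trisubstituted enol silane 9 should be oxidised at the anode well before the acyl-deactivated enol acetate 11, and methanol-assisted loss of the silyl group from its radical cation should leave an electrophilic secondary α-keto radical at C15 that adds to the unhindered, electron-rich CH2 terminus of 11; the α-acetoxy radical so formed is oxidised to an acyloxycarbenium ion, which methanol de-acetylates to the C17 ketone, so two electrons pass per C15–C16 bond. The closest known reactions are the (NH4)2Ce(NO3)6 (tetravalent cerium) cross-coupling of a 1,2-disubstituted with a 1-substituted silyl enol ether, the Mn(OAc)3 (trivalent manganese) addition of ketones to isopropenyl acetate and intramolecular anodic couplings of silyl enol ethers with alkenes; an intermolecular anodic union of an enol silane with an enol acetate has not been shown. No ring is closed in this step. The new stereocentre C15 is formed without any controlling element and is racemic, which is of no consequence because it becomes sp2 in the furan. The selectivity needed is cross-coupling over homo-coupling and over capture of the oxidised radical by methanol, and it rests on the gap in oxidation potential between 9 and 11, on the polarity match of an electrophilic radical with a donor alkene, and on slow addition of 9 into a large excess of 11 at low current density. Regiochemistry is fixed by the substrates, since only C15 of 9 carries the enol double bond and only C1 of 11 is a CH2 terminus.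

Step 7
Reactants: 12 racemic methyl 15-methyl-14,17-dioxodocosanoate
Product: 13 methyl 13-(3-methyl-5-pentylfuran-2-yl)tridecanoate
Conditions: TsOH·H2O (10 mol%), toluene, reflux, Dean–Stark, Ar
Reagents that add atoms: none
Why: Paal–Knorr furan synthesis: acid-catalysed enolisation of one ketone, attack of the enol oxygen on the other protonated carbonyl (5-exo-trig) and loss of water with azeotropic removal should give the aromatic ring, in which C15 becomes sp2 and the methyl, H and both chains sit where the diketone placed them; the methyl ester is inert to anhydrous TsOH.

Step 8
Reactants: 13 methyl 13-(3-methyl-5-pentylfuran-2-yl)tridecanoate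
Product: 15 13-(3-methyl-5-pentylfuran-2-yl)tridecanoic acid, via lithium carboxylate 14 (not isolated)
Conditions: LiOH·H2O (3 equiv), THF–MeOH–H2O 3:1:1, rt, Ar; then cold 1 M HCl to pH 4
Reagents that add atoms: lithium hydroxide, [Li+].[OH-]
Why: Saponification (acyl–oxygen cleavage by hydroxide): the trialkylfuran is stable to base, and brief cold acidification under argon with exclusion of light spares the acid- and oxygen-sensitive ring.

Compound list
1 | tetradecanedioic acid | OC(=O)CCCCCCCCCCCCC(=O)O | starting material
2 | 14-methoxy-14-oxotetradecanoic acid | COC(=O)CCCCCCCCCCCCC(=O)O | intermediate
3 | methyl 14-(1H-imidazol-1-yl)-14-oxotetradecanoate (acyl imidazolide) | COC(=O)CCCCCCCCCCCCC(=O)n1ccnc1 | intermediate (not isolated)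
4 | methyl 14-[methoxy(methyl)amino]-14-oxotetradecanoate | COC(=O)CCCCCCCCCCCCC(=O)N(C)OC | intermediate
5 | vinylmagnesium bromide | C=C[Mg]Br | starting material
6 | bromomagnesium salt of methyl 14-hydroxy-14-[methoxy(methyl)amino]hexadec-15-enoate (racemic tetrahedral chelate) | COC(=O)CCCCCCCCCCCCC(C=C)(O[Mg]Br)N(C)OC | intermediate (not isolated)
7 | methyl 14-oxohexadec-15-enoate | C=CC(=O)CCCCCCCCCCCCC(=O)OC | intermediate
8 | triethylsilane | CC[SiH](CC)CC | starting material
9 | methyl (Z)-14-(triethylsilyloxy)hexadec-14-enoate | C/C=C(/CCCCCCCCCCCCC(=O)OC)O[Si](CC)(CC)CC | intermediate
10 | hept-1-yne | CCCCCC#C | starting material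
11 | hept-1-en-2-yl acetate | C=C(CCCCC)OC(C)=O | intermediate
12 | racemic methyl 15-methyl-14,17-dioxodocosanoate | CCCCCC(=O)CC(C)C(=O)CCCCCCCCCCCCC(=O)OC | intermediate
13 | methyl 13-(3-methyl-5-pentylfuran-2-yl)tridecanoate | CCCCCc1cc(C)c(CCCCCCCCCCCCC(=O)OC)o1 | intermediate
14 | lithium 13-(3-methyl-5-pentylfuran-2-yl)tridecanoate | CCCCCc1cc(C)c(CCCCCCCCCCCCC(=O)[O-])o1.[Li+] | intermediate (not isolated)
15 | 13-(3-methyl-5-pentylfuran-2-yl)tridecanoic acid | CCCCCc1cc(C)c(CCCCCCCCCCCCC(=O)O)o1 | target

Total step count: 8. Longest linear sequence: 7 (steps 1, 2, 3, 4, 6, 7, 8); step 5 is a one-step branch that joins at step 6.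

Steps most likely to fail

Step 6 (the proposed new method). The enol silane may couple with itself, the α-keto radical may be oxidised further and captured by methanol before it meets the alkene, or the silyl group may be lost by methanolysis before electron transfer. The fallback sets out from 9 and returns at 12, and uses the known chemical cross-coupling of two silyl enol ethers. Purchased heptan-2-one (CCCCCC(C)=O) is deprotonated at the methyl group with LiN(iPr)2 in THF at −78 °C and silylated with Me3SiCl to give trimethyl(hept-1-en-2-yloxy)silane F1. Compound 9 and an excess of F1 are then treated with (NH4)2Ce(NO3)6 (2.2 equiv, tetravalent cerium as one-electron oxidant) and NaHCO3 in MeCN at room temperature. The more electron-rich trisubstituted enol silane should be oxidised first, its radical should add to the CH2 terminus of F1, and a second oxidation with desilylation should give 12. This replaces the electrode by a stoichiometric oxidant and the enol acetate by a silyl enol ether acceptor.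

Step 3. The Grignard reagent may attack the methyl ester, the released amine or a second equivalent of the Grignard reagent may add to the new enone, or the vinyl ketone may oligomerise on concentration. The fallback sets out from 2 and returns at 7, and avoids both the organomagnesium reagent and the basic amine. Compound 2 is converted with (COCl)2 and catalytic DMF in CH2Cl2 into methyl 14-chloro-14-oxotetradecanoate F2. F2 is then coupled with tributyl(vinyl)stannane under PdCl2(PPh3)2 (2 mol%, reduced in the flask to zerovalent palladium) in toluene at 60 °C. This Stille acylation should give 7 directly and leaves esters alone.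

Step 4. The silane may add 1,2 to the carbonyl group, the enone may oligomerise before hydride transfer, or the silyl group may be lost by hydrolysis during isolation. The fallback sets out from 7 and returns at 9, and replaces the catalytic Si–H addition by a stoichiometric conjugate hydride transfer with separate O-silylation. Compound 7 is treated with [(Ph3P)CuH]6 (0.4 equiv of hexamer) in the presence of Et3SiCl (2 equiv) in toluene at room temperature. The hydride of monovalent copper adds to the terminal carbon, and the regiodefined copper enolate is trapped on oxygen to give 9, which is then used crude after filtration through basic alumina. Esters are not reduced by this reagent.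

Further compounds
F1 | step 6 | trimethyl(hept-1-en-2-yloxy)silane | C=C(CCCCC)O[Si](C)(C)C
F2 | step 3 | methyl 14-chloro-14-oxotetradecanoate | COC(=O)CCCCCCCCCCCCC(=O)Cl
F0 | step 4 | none | none
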